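Cuts (germacrane numbering): the acetates and the C3/C9 configurations go back to a 3,9-dione. C12=O and the O6–C12 bond go back to a C7 isopropenyl group beside C6–OH. Then C6–C7 is cut, then C7=C11, C9–C8, C1=C10, C3–C2, C3–C4 and O–C12.
Enabling feature: O6–C6 is flanked by the Z-C4=C5 olefin and C7 carries C11, which is a homoallylic allyl carbinol. Joining O6 to C12 along the lactone path C6–O–C12–C11–C7 merges the five- and ten-membered rings into one 13-membered (Z,Z,E)-diallyl ether. Its transannular [2,3]-Wittig shift forms C6–C7 and contracts 13 to 10.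
Forward: three C5 units are joined head to tail (Z-C4=C5 from a Z-vinyl iodide, Z-C1=C10 locked in a δ-lactone by RCM). Macro-RCM closes the 13-ring, the Wittig shift gives the carbocycle, and hydroboration/oxidation closes the γ-lactone last.
Stereochemistry: two reagent-controlled allylborations set temporary 3R,9S carbinols, which are peripheral in the folded transition state and relay to C6 and C7. C11 comes from hydroboration anti to C6. The final 3S,9R centres come from peripheral hydride attack on the 3,9-dione.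

Key step: step 10

Remarks: germacrane numbering C1–C15 is used for every intermediate. The C6 descriptor reads R in 20 and S from 22 on only because the CIP ranks change. Both antipodes of B-allyldiisopinocampheylborane are taken as purchasable solutions.

Step 1
Reactants: 1 but-2-yn-1-ol
Product: 3 (Z)-3-iodobut-2-en-1-ol, via cyclic alkenylalanate 2 (not isolated)
Conditions: NaAlH2(OCH2CH2OMe)2 (Red-Al), Et2O, 0 °C to rt; then I2, THF, −78 °C
Reagents that add atoms: iodine, II
Why: Hydroxyl-directed trans-hydroalumination of the propargylic alcohol places aluminium on C4 inside a five-membered alanate, and iodinolysis with retention gives only the Z-iodide (hydroalumination–iodination), which fixes the Z-C4=C5 geometry.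

Step 2
Reactants: 3 (Z)-3-iodobut-2-en-1-ol; 4 3-bromo-2-methylprop-1-ene
Product: 5 (Z)-3-iodobut-2-en-1-yl 2-methylprop-2-en-1-yl ether
Conditions: NaH, Bu4NI (cat.), THF, 0 °C to rt
Reagents that add atoms: 3-bromo-2-methylprop-1-ene (4), C=C(C)CBr
Why: Williamson ether synthesis of a primary alkoxide with an unhindered allylic bromide brings in C11, C12 and C13 on the oxygen that ends as O6.

Step 3
Reactants: 5 (Z)-3-iodobut-2-en-1-yl 2-methylprop-2-en-1-yl ether
Product: 7 (Z)-2-methyl-4-[(2-methylprop-2-en-1-yl)oxy]but-2-enal, via vinyllithium 6 (not isolated)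
Conditions: t-BuLi (2.1 equiv), Et2O, −78 °C; then DMF; aq. work-up
Reagents that add atoms: N,N-dimethylformamide, CN(C)C=O
Why: Iodine–lithium exchange keeps the olefin geometry, and formylation of the vinyllithium with DMF delivers C3 as the Z-enal.

Step 4
Reactants: 7 (Z)-2-methyl-4-[(2-methylprop-2-en-1-yl)oxy]but-2-enal; 8 B-allyldiisopinocampheylborane derived from (−)-α-pinene
Product: 10 (2Z,4R)-3-methyl-1-[(2-methylprop-2-en-1-yl)oxy]hepta-2,6-dien-4-ol, via borinate 9 (not isolated)
Conditions: 8 (1.3 equiv), Et2O, −78 °C; then NaOH, H2O2, 0 °C to rt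
Reagents that add atoms: B-allyldiisopinocampheylborane (8), C=CCB([C@H]1C[C@H]2C[C@@H]([C@@H]1C)C2(C)C)[C@H]1C[C@H]2C[C@@H]([C@@H]1C)C2(C)C
Why: Brown asymmetric allylboration through the closed chair transition state adds allyl (C2, C1) to the Re face of the enal and sets the temporary 3R carbinol under reagent control.

Step 5
Reactants: 10 (2Z,4R)-3-methyl-1-[(2-methylprop-2-en-1-yl)oxy]hepta-2,6-dien-4-ol; 11 methacryloyl chloride
Product: 12 methacrylate of 10
Conditions: Et3N, DMAP (cat.), CH2Cl2, 0 °C
Reagents that add atoms: methacryloyl chloride (11), C=C(C)C(=O)Cl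
Why: DMAP-catalysed acylation of a secondary alcohol installs C9, C10 and C14 as a metathesis partner tethered through O3.

Step 6
Reactants: 12 methacrylate of 10
Product: 13 (6R)-3-methyl-6-{(2Z)-4-[(2-methylprop-2-en-1-yl)oxy]but-2-en-2-yl}-5,6-dihydro-2H-pyran-2-one
Conditions: second-generation Grubbs catalyst, RuCl2(=CHPh)(PCy3)(H2IMes) (5 mol %), CH2Cl2 (5 mM), reflux
Reagents that add atoms: none
Why: Ring-closing metathesis of the methacrylate with the only monosubstituted olefin gives the α-methyl unsaturated δ-lactone, whose six-membered ring can hold only a cis olefin and so locks Z-C1=C10, while the other olefins are too hindered or too remote to compete.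

Step 7
Reactants: 13 δ-lactone
Product: 14 lactol of 13 (anomer mixture)
Conditions: i-Bu2AlH (1.1 equiv), CH2Cl2, −78 °C; aq. Rochelle salt
Reagents that add atoms: none
Why: Partial lactone reduction stops at the aluminium hemiacetal at low temperature and gives the lactol, the ring tautomer of the Z-enal at C9.

Step 8
Reactants: 14 lactol; 15 B-allyldiisopinocampheylborane derived from (+)-α-pinene
Product: 17 (4S,5Z,8R,9Z)-5,9-dimethyl-11-[(2-methylprop-2-en-1-yl)oxy]undeca-1,5,9-triene-4,8-diol, via borinate 16 (not isolated)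
Conditions: 15 (2.5 equiv), Et2O, −78 to 0 °C; then NaOH, H2O2
Reagents that add atoms: B-allyldiisopinocampheylborane (15), C=CCB([C@@H]1C[C@@H]2C[C@H]([C@H]1C)C2(C)C)[C@@H]1C[C@@H]2C[C@H]([C@H]1C)C2(C)C
Why: Brown allylboration of the open hydroxy-enal tautomer adds allyl (C8, C7) to the Si face and sets the temporary 9S carbinol under reagent control, the remote C3 centre having no influence.

Step 9
Reactants: 17 acyclic triene-ether diol
Product: 18 (3Z,5R,7Z,9S,11E)-4,8,12-trimethyl-1-oxacyclotrideca-3,7,11-triene-5,9-diol (ring C5 = C3, ring C9 = C9)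
Conditions: second-generation Hoveyda–Grubbs catalyst, RuCl2(=CH-C6H4-2-OiPr)(H2IMes) (10 mol %), toluene (1 mM), 80 °C, argon purge
Reagents that add atoms: none
Why: Macrocyclic ring-closing metathesis joins the only monosubstituted olefin to the 1,1-disubstituted ether olefin, and the E-C7=C11 isomer, with the ring branches C8 and C12 trans, should prevail in a 13-ring that already holds two Z olefins.

Step 10
Reactants: 18 13-membered diallyl ether diol
Product: 20 (3R,6R,7S,9S)-germacra-1(10)Z,4Z,11-triene-3,6,9-triol, via trilithio species 19 (not isolated)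
Conditions: s-BuLi (3.5 equiv), THF, −78 to −25 °C; then H2O
Reagents that add atoms: none
Why: s-BuLi first turns C3–OH and C9–OH into lithium alkoxides and then removes an allylic, α-oxygenated hydrogen at C6; the 1-oxyallyllithium bonds from C6 to C7 through a five-membered envelope (C6, O, C12, C11, C7) while O–C12 breaks, a concerted [2,3]-Wittig shift that leaves O on C6 and turns C11–C12 into the isopropenyl olefin. The closest known reaction type is the transannular [2,3]-Wittig ring contraction of 13-membered diallylic ethers to ten-membered dienols. One ring is closed, the ten-membered carbocycle, by sigmatropic contraction of the 13-ring (transannular, no high dilution), and the five-membered array exists only in the transition state. C7 is controlled by the E-C7=C11 geometry, which with C5 exo on the envelope gives the anti O6/C11 pair, that is trans H6/H7. C6 is controlled by C3: allylic 1,3-strain keeps C3–H in the plane of Z-C4=C5, the short bridge C2–C1=C10–C9–C8 can span only if C2 and C7 lie on the same face of that plane, so O3–Li and the C6–Li contact stay on the outer face and C7 bonds with inversion on the inner face, which for 3R gives the C6 configuration of the target, and the 9S alkoxide is peripheral in the same fold (matched pair). The step needs lithiation at C6 and not at C12 or C2, no 1,4-elimination across C6–C5=C4–C3 and no anionic oxy-Cope shift of the product: C6–H is the only hydrogen that is allylic, α to the ether oxygen and cis to an alkoxide that delivers the base, oxide cannot leave from C3, and the lithium counter-ion below −25 °C keeps the 3-oxido-1,5-diene intact.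

Step 11
Reactants: 20 triol
Product: 22 (3R,6S,7S,9S,11R)-germacra-1(10)Z,4Z-diene-3,6,9,12-tetraol, via tetraboryl intermediate 21 (not isolated)
Conditions: 9-BBN (5 equiv), THF, 0 °C to rt; then NaOH, H2O2
Reagents that add atoms: hydrogen peroxide, OO
Why: In this hydroboration–oxidation 9-BBN first caps the three hydroxyls as borinates and then adds only to the 1,1-disubstituted C11=C12 olefin, anti to the bulky C6 branch in the conformer with C7–H eclipsing the olefin (the sense known for trans-2-isopropenylcyclohexanols such as isopulegol), which sets 11R.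

Step 12
Reactants: 22 tetraol
Product: 24 (3R,6S,7S,9S,11R)-3,9-dihydroxygermacra-1(10)Z,4Z-dien-12,6-olide, via lactol 23 (not isolated)
Conditions: TEMPO (0.2 equiv), PhI(OAc)2 (2.5 equiv), CH2Cl2, rt
Reagents that add atoms: none
Why: In this nitroxyl-catalysed oxidative lactonisation the primary C12 alcohol is oxidised fastest, O6 traps the aldehyde as the five-membered lactol and this is oxidised on to the γ-lactone under neutral conditions that leave C11 untouched, and any early oxidation at C3 or C9 only anticipates step 13.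

Step 13
Reactants: 24 dihydroxy lactone
Product: 25 (6S,7S,11R)-3,9-dioxogermacra-1(10)Z,4Z-dien-12,6-olide
Conditions: activated MnO2 (excess), CH2Cl2, rt
Reagents that add atoms: none
Why: MnO2 oxidation is selective for allylic alcohols and neutral, so both temporary carbinols become enones without epimerisation at C11 or enolisation at C2.

Step 14
Reactants: 25 diketo lactone
Product: 26 (3S,6S,7S,9R,11R)-3,9-dihydroxygermacra-1(10)Z,4Z-dien-12,6-olide
Conditions: NaBH4, CeCl3·7H2O, MeOH, −78 °C
Reagents that add atoms: none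
Why: In this Luche 1,2-reduction H6 is held in the plane of Z-C4=C5 by allylic 1,3-strain and the trans-lactone fixes the fold, so each carbonyl shows only its peripheral face, hydride enters there and turns O3 and O9 towards the ring, which should give 3S and 9R.

Step 15
Reactants: 26 (3S,9R)-diol lactone
Product: 27 (3S,6S,7S,9R,11R)-3,9-diacetoxygermacra-1(10)Z,4Z-dien-12,6-olide (target)
Conditions: Ac2O, pyridine, DMAP (cat.), CH2Cl2, 0 °C to rt
Reagents that add atoms: acetic anhydride, CC(=O)OC(C)=O
Why: DMAP-catalysed acetylation of both secondary alcohols uses a base too weak to epimerise C11 and gives the target.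

Compound list
1 | but-2-yn-1-ol | CC#CCO | starting material
2 | sodium cyclic alkenylalanate | CC1=CCO[Al-]1(OCCOC)OCCOC.[Na+] | intermediate
3 | (Z)-3-iodobut-2-en-1-ol | C/C(I)=C/CO | intermediate
4 | 3-bromo-2-methylprop-1-ene | C=C(C)CBr | starting material
5 | (Z)-3-iodobut-2-en-1-yl 2-methylprop-2-en-1-yl ether | C/C(I)=C/COCC(C)=C | intermediate
6 | Z-vinyllithium from 5 | C/C([Li])=C/COCC(C)=C | intermediate
7 | (Z)-2-methyl-4-[(2-methylprop-2-en-1-yl)oxy]but-2-enal | C/C(C=O)=C/COCC(C)=C | intermediate
8 | B-allyldiisopinocampheylborane from (−)-α-pinene | C=CCB([C@H]1C[C@H]2C[C@@H]([C@@H]1C)C2(C)C)[C@H]1C[C@H]2C[C@@H]([C@@H]1C)C2(C)C | starting material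
9 | diisopinocampheylborinate of 10 | C=CC[C@@H](OB([C@H]1C[C@H]2C[C@@H]([C@@H]1C)C2(C)C)[C@H]1C[C@H]2C[C@@H]([C@@H]1C)C2(C)C)/C(C)=C\COCC(C)=C | intermediate
10 | (2Z,4R)-3-methyl-1-[(2-methylprop-2-en-1-yl)oxy]hepta-2,6-dien-4-ol | C=CC[C@@H](O)/C(C)=C\COCC(C)=C | intermediate
11 | methacryloyl chloride | C=C(C)C(=O)Cl | starting material
12 | methacrylate of 10 | C=CC[C@@H](OC(=O)C(C)=C)/C(C)=C\COCC(C)=C | intermediate
13 | (6R)-3-methyl-6-{(2Z)-4-[(2-methylprop-2-en-1-yl)oxy]but-2-en-2-yl}-5,6-dihydro-2H-pyran-2-one | O=C1O[C@H](CC=C1C)/C(C)=C\COCC(C)=C | intermediate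
14 | lactol of 13 (anomer mixture) | OC1O[C@H](CC=C1C)/C(C)=C\COCC(C)=C | intermediate
15 | B-allyldiisopinocampheylborane from (+)-α-pinene | C=CCB([C@@H]1C[C@@H]2C[C@H]([C@H]1C)C2(C)C)[C@@H]1C[C@@H]2C[C@H]([C@H]1C)C2(C)C | starting material
16 | O9-diisopinocampheylborinate of 17 | C=CC[C@H](OB([C@@H]1C[C@@H]2C[C@H]([C@H]1C)C2(C)C)[C@@H]1C[C@@H]2C[C@H]([C@H]1C)C2(C)C)/C(C)=C\C[C@@H](O)/C(C)=C\COCC(C)=C | intermediate
17 | (4S,5Z,8R,9Z)-5,9-dimethyl-11-[(2-methylprop-2-en-1-yl)oxy]undeca-1,5,9-triene-4,8-diol | C=CC[C@H](O)/C(C)=C\C[C@@H](O)/C(C)=C\COCC(C)=C | intermediate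
18 | (3Z,5R,7Z,9S,11E)-4,8,12-trimethyl-1-oxacyclotrideca-3,7,11-triene-5,9-diol | O1C/C=C(/C)[C@H](O)C/C=C(/C)[C@@H](O)C/C=C(\C)C1 | intermediate
19 | C6-lithio dilithium dialkoxide of 18 | [Li]C1/C=C(/C)[C@H]([O-])C/C=C(/C)[C@@H]([O-])C/C=C(\C)CO1.[Li+].[Li+] | intermediate
20 | (3R,6R,7S,9S)-germacra-1(10)Z,4Z,11-triene-3,6,9-triol | O[C@@H]1C/C=C(/C)[C@@H](O)C[C@@H](C(C)=C)[C@@H](/C=C\1C)O | intermediate
21 | tris-O-(9-BBN) C12-(9-BBN) adduct of 20 | B2(C3CCCC2CCC3)O[C@@H]1C/C=C(/C)[C@@H](OB2C3CCCC2CCC3)C[C@@H]([C@@H](C)CB2C3CCCC2CCC3)[C@@H](/C=C\1C)OB2C3CCCC2CCC3 | intermediate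
22 | (3R,6S,7S,9S,11R)-germacra-1(10)Z,4Z-diene-3,6,9,12-tetraol | O[C@@H]1C/C=C(/C)[C@@H](O)C[C@@H]([C@@H](C)CO)[C@@H](/C=C\1C)O | intermediate
23 | 12,6-lactol of 22 | O[C@@H]1C/C=C(/C)[C@@H](O)C[C@@H]2[C@@H](/C=C\1C)OC(O)[C@@H]2C | intermediate
24 | (3R,6S,7S,9S,11R)-3,9-dihydroxygermacra-1(10)Z,4Z-dien-12,6-olide | O[C@@H]1C/C=C(/C)[C@@H](O)C[C@@H]2[C@@H](/C=C\1C)OC(=O)[C@@H]2C | intermediate
25 | (6S,7S,11R)-3,9-dioxogermacra-1(10)Z,4Z-dien-12,6-olide | O=C1C/C=C(/C)C(=O)C[C@@H]2[C@@H](/C=C\1C)OC(=O)[C@@H]2C | intermediate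
26 | (3S,6S,7S,9R,11R)-3,9-dihydroxygermacra-1(10)Z,4Z-dien-12,6-olide | O[C@H]1C/C=C(/C)[C@H](O)C[C@@H]2[C@@H](/C=C\1C)OC(=O)[C@@H]2C | intermediate
27 | (3S,6S,7S,9R,11R)-3,9-diacetoxygermacra-1(10)Z,4Z-dien-12,6-olide | CC(=O)O[C@H]1C/C=C(/C)[C@H](OC(C)=O)C[C@@H]2[C@@H](/C=C\1C)OC(=O)[C@@H]2C | target

Total step count: 15. Longest linear sequence: 15 steps (from but-2-yn-1-ol).

Steps most likely to fail

Step 10. Lithiation of the dialkoxide may take place at C12 or C2, a [1,2]-shift may compete, or the face selection at C6/C7 may be poor.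
Fallback: the same bond is closed on acyclic material by an intramolecular Nozaki–Hiyama–Kishi allylation. It sets out from 17 and comes back at 20.
- Silylation of 17 (TBSOTf, 2,6-lutidine) gives the bis-TBS ether F1.
- DDQ in wet CH2Cl2 abstracts hydride from the prenyl-type C6 position and releases the Z-enal F2.
- Cross-metathesis with 4 gives the allylic bromide F3. Its olefin geometry does not matter because allylchromium species equilibrate.
- CrCl2 in THF/DMF under high dilution joins the γ-carbon C7 to C6 with anti selectivity and gives the ring alcohol F4.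
- TBAF gives 20.

Step 9. Intermolecular metathesis may lead to oligomers, or the ring may close to the wrong geometry at C7=C11, which cannot reach the envelope of step 10.
Fallback: the geometry is set by cross-metathesis with an enal and the ring is closed by Williamson etherification. It sets out from 17 and comes back at 18.
- The bis-TBS ether F1, made as above, undergoes cross-metathesis with excess methacrolein at normal concentration to give the E-enal F5.
- NaBH4/CeCl3 gives the allylic alcohol F6.
- MsCl/Et3N followed by LiCl gives the allylic chloride F7.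
- DDQ in wet CH2Cl2 frees C6 as the chloro Z-enal F8.
- NaBH4/CeCl3 gives the hydroxy chloride F9.
- NaH in THF under high dilution closes the ether to the bis-TBS macrocycle F10.
- TBAF gives 18.

Step 14. Hydride may enter from the wrong face at one of the two carbonyls, or the doubly activated C2 methylene of 25 may enolise with loss of the Z-C1=C10 geometry.
Fallback: inversion by substitution replaces the redox relay. It sets out from 24 and comes back at 27. A double Mitsunobu reaction of 24 with acetic acid (PPh3, DIAD, toluene, 0 °C), a reaction type known for 2-methylcycloalk-2-enols, would invert C3 and C9 and place both acetates in one operation, skipping 25 and 26.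

Further compounds
F1 | step 10 | bis-TBS ether of 17 | C=CC[C@H](O[Si](C)(C)C(C)(C)C)/C(C)=C\C[C@@H](O[Si](C)(C)C(C)(C)C)/C(C)=C\COCC(C)=C
F2 | step 10 | C6 Z-enal with terminal olefin | C=CC[C@H](O[Si](C)(C)C(C)(C)C)/C(C)=C\C[C@@H](O[Si](C)(C)C(C)(C)C)/C(C)=C\C=O
F3 | step 10 | C12 allylic bromide C6 enal | BrC/C(C)=C/C[C@H](O[Si](C)(C)C(C)(C)C)/C(C)=C\C[C@@H](O[Si](C)(C)C(C)(C)C)/C(C)=C\C=O
F4 | step 10 | 3,9-bis-O-TBS ether of 20 | CC(C)(C)[Si](C)(C)O[C@@H]1C/C=C(/C)[C@@H](O[Si](C)(C)C(C)(C)C)C[C@@H](C(C)=C)[C@@H](/C=C\1C)O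
F5 | step 9 | C12 E-enal of F1 | O=C/C(C)=C/C[C@H](O[Si](C)(C)C(C)(C)C)/C(C)=C\C[C@@H](O[Si](C)(C)C(C)(C)C)/C(C)=C\COCC(C)=C
F6 | step 9 | C12 allylic alcohol | OC/C(C)=C/C[C@H](O[Si](C)(C)C(C)(C)C)/C(C)=C\C[C@@H](O[Si](C)(C)C(C)(C)C)/C(C)=C\COCC(C)=C
F7 | step 9 | C12 allylic chloride | ClC/C(C)=C/C[C@H](O[Si](C)(C)C(C)(C)C)/C(C)=C\C[C@@H](O[Si](C)(C)C(C)(C)C)/C(C)=C\COCC(C)=C
F8 | step 9 | C12 chloride C6 Z-enal | ClC/C(C)=C/C[C@H](O[Si](C)(C)C(C)(C)C)/C(C)=C\C[C@@H](O[Si](C)(C)C(C)(C)C)/C(C)=C\C=O
F9 | step 9 | C12 chloride C6 alcohol | ClC/C(C)=C/C[C@H](O[Si](C)(C)C(C)(C)C)/C(C)=C\C[C@@H](O[Si](C)(C)C(C)(C)C)/C(C)=C\CO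
F10 | step 9 | bis-TBS ether of 18 | O1C/C=C(/C)[C@H](O[Si](C)(C)C(C)(C)C)C/C=C(/C)[C@@H](O[Si](C)(C)C(C)(C)C)C/C=C(\C)C1
F0 | step 14 | none | none
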